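(The earlier runs and the new flask come from a simulation with constants of no real substance; noise was put on by code.)

The ratio of two log-losses, the logarithm of charge over what is left for the left-handed substrate against the same for the right-handed substrate, is the selectivity factor of a single-handed free catalyst working through a racemate with reagent, and with fractions left instead of fractions made we need one further number for this flask.

all flasks: left-handed substrate 20 mM; right-handed substrate 20 mM; free catalyst 0.40 mM; impurity 0.29 mM
- Tuesday's: reagent 20 mM; run made earlier
- Saturday's: reagent 80 mM; run made earlier
- flask: reagent 40.0 mM; time 4.0 min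

- Tuesday's (time / min: right-handed substrate / %, left-handed substrate / %): 0.833: 47.7, 35.4; 1.50: 47.3, 33.1; 2.50: 49.6, 30.5; 3.00: 49.0, 27.9
- Saturday's (time / min: right-handed substrate / %, left-handed substrate / %): 0.250: 47.4, 24.0; 0.667: 43.4, 15.8; 1.33: 40.7, 8.4; 3.00: 40.3, 4.2

(standard deviation of a reading: 1 percentage point)

- free catalyst is single-handed; left-handed substrate and right-handed substrate are mirror images of each other, charged as a racemate, each of them at the stated concentration
- steps thought possible: free catalyst + left-handed substrate <-> catalyst intermediate A; free catalyst + right-handed substrate <-> catalyst intermediate B; reagent + catalyst intermediate A -> free catalyst + left-handed product; reagent + catalyst intermediate B -> free catalyst + right-handed product; free catalyst + impurity -> spent catalyst A; reagent <-> dormant form; 2 free catalyst -> spent catalyst B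

* whether the excess of right-handed substrate over left-handed substrate among what is left of the two reaches 98 % by 4.0 min (yes / no)
* the highest excess of right-handed substrate over left-handed substrate among what is left of the two up to 4.0 min

Saturday's last reading puts the ratio at 11.5, since Tuesday's right-handed substrate has lost too little against the scatter to serve. The left-handed log-loss at 3.00 min reads 0.583 on Tuesday and 2.48 on Saturday, which per mM of reagent charged is 0.0292 mM⁻¹ and 0.0310 mM⁻¹, close although Saturday's charge is 4.00 times Tuesday's. So we multiply their mean by the flask's 40.0 mM and get 1.20, the dose, meaning the left-handed log-loss bought by the reagent charged.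

In this flask the dose leaves 30.0 % of the left-handed charge and 90.1 % of the right-handed, an excess of 50.0 %, which grows with the dose, so we take it as the top. Was one number enough? Setting the right-handed loss to zero in the formula gives 53.8 %, so the selectivity factor moves the answer by 3.8 percentage points. But the dose belongs to 3.00 min, not to 4.0 min, and we leave that last stretch out of our figure, although the left-handed readings of both runs were still falling at their end. The excess wanted, 98 %, needs a left-to-right ratio of 0.0101, and our flask stands at 0.333, so we say no.

The forecast says no with a top of 53 %, between 45 % and 62 %, “still rising at 4 min, and far below 98%”, which is above our figure.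

The flask gives no and a top of 48.8 %, with 31 % of the left-handed charge left at 4.00 min, a log-loss of 1.17 against our dose of 1.20.

    free catalyst + left-handed substrate ⇌ catalyst intermediate A (K = 58.0 M⁻¹, k = 3000 M⁻¹ s⁻¹)
    free catalyst + right-handed substrate ⇌ catalyst intermediate B (K = 11.0 M⁻¹, k = 26000 M⁻¹ s⁻¹)
    reagent + catalyst intermediate A → free catalyst + left-handed product (k = 220 M⁻¹ s⁻¹)
    reagent + catalyst intermediate B → free catalyst + right-handed product (k = 100 M⁻¹ s⁻¹)
    free catalyst + impurity → spent catalyst A (k = 3900 M⁻¹ s⁻¹)
    reagent ⇌ dormant form (K = 1.90, k = 0.0140 s⁻¹)
    2 free catalyst → spent catalyst B (k = 200 M⁻¹ s⁻¹)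

The half-life of free catalyst against the impurity, 0.61 s with the charges as at the start, is far shorter than the 0.321 min by which half the left-handed binding turnover up to 4.0 min is done. Spent catalyst A holds 72.2 % of the catalyst at 0.400 min and 72.5 % at 4.00 min. In a neighbour flask charged with 24 mM of reagent the dose is 0.722, which leaves 48.6 % of the left-handed charge and an excess of 31.8 %. That flask computes to 51 % left and a top of 29.8 %.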